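**Strategy.** Everything rests on the C4–C5 disconnection of ring A. Ring B (a C5=C6–C7=O enone from an asymmetric Diels–Alder reaction), the hydroxy-succinimide side chain and a C10 arm carrying the C2/C3 dichloride and an isopropenyl C4 terminus are assembled first. A cobalt hydride then transfers a hydrogen atom to that olefin; the tertiary C4 radical closes ring A onto C5 and the enone is regenerated, so one operation forms the final ring and the quaternary gem-dimethyl carbon beside the preset dichloride. The step exploits the 1,3-relation of the C7 oxygen to C5: as a ketone it makes C5 a radical acceptor. Hydrogenation from the α-face later sets H-5.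

Key step: step 14

Remark: carbons are numbered as in a labdane (C1–C10 decalin, C11–C16 side chain and imide, C17 exocyclic methylene); α/β refer to the usual orientation with the C10 methyl β; TBS = tert-butyldimethylsilyl.
Remark: the succinimide N–H is carried unprotected; where a Grignard reagent or a silyl triflate is used, one extra equivalent is spent on it.
Remark: 14 is a mixture at C5 and 22–25 are mixtures at C8; both centres become sp2 later.

Step 1
Reactants: 1 (R)-4-benzyloxazolidin-2-one; 2 methyl 4-chloro-4-oxobutanoate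
Product: 3 (R)-4-benzyl-3-(4-methoxy-4-oxobutanoyl)oxazolidin-2-one
Conditions: n-BuLi, THF, −78 °C; then 2, −78 → 0 °C
Reagents that add atoms: none
Why: N-acylation of the lithiated oxazolidinone by the acid chloride gives the imide needed for an auxiliary-controlled aldol reaction; no stereocenter is formed.

Step 2
Reactants: 3 (R)-4-benzyl-3-(4-methoxy-4-oxobutanoyl)oxazolidin-2-one; 4 3-(benzyloxy)propanal
Product: 5 methyl (3R,4S)-3-[(R)-4-benzyl-2-oxooxazolidine-3-carbonyl]-6-(benzyloxy)-4-hydroxyhexanoate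
Conditions: Bu2BOTf, iPr2NEt, CH2Cl2, 0 °C; 4, −78 → 0 °C; then pH 7 buffer, MeOH, H2O2
Reagents that add atoms: none
Why: Evans syn-aldol reaction: the Z boron enolate, formed at the imide α-CH2 (more acidic than the ester α-CH2), reacts through a chair Zimmerman–Traxler transition state on the face left open by the (R)-benzyl group, which sets 12S (hydroxyl carbon) and 13R (future imide carbon).

Step 3
Reactants: 5 methyl (3R,4S)-3-[(R)-4-benzyl-2-oxooxazolidine-3-carbonyl]-6-(benzyloxy)-4-hydroxyhexanoate
Product: 6 methyl (3R,4S)-3-[(R)-4-benzyl-2-oxooxazolidine-3-carbonyl]-6-(benzyloxy)-4-(tert-butyldimethylsilyloxy)hexanoate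
Conditions: TBSOTf, 2,6-lutidine, CH2Cl2, 0 °C
Reagents that add atoms: tert-butyldimethylsilyl triflate, CC(C)(C)[Si](C)(C)OS(=O)(=O)C(F)(F)F
Why: Silylation of the secondary alcohol blocks lactonization onto the ester in step 4 and protects O-12 to the end.

Step 4
Reactants: 6 methyl (3R,4S)-3-[(R)-4-benzyl-2-oxooxazolidine-3-carbonyl]-6-(benzyloxy)-4-(tert-butyldimethylsilyloxy)hexanoate
Product: 8 (R)-3-[(S)-3-(benzyloxy)-1-(tert-butyldimethylsilyloxy)propyl]pyrrolidine-2,5-dione, via carboxamide ester 7 (not isolated)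
Conditions: NH3 (7 M in MeOH), 0 → 23 °C
Reagents that add atoms: ammonia, N
Why: Aminolysis of the exocyclic imide carbonyl releases the auxiliary, and the carboxamide nitrogen then closes onto the methyl ester (5-exo-trig acyl substitution) to form the succinimide ring without touching C12 or C13.

Step 5
Reactants: 8 (R)-3-[(S)-3-(benzyloxy)-1-(tert-butyldimethylsilyloxy)propyl]pyrrolidine-2,5-dione
Product: 9 (R)-3-[(S)-1-(tert-butyldimethylsilyloxy)-3-hydroxypropyl]pyrrolidine-2,5-dione
Conditions: H2 (1 atm), Pd/C, EtOAc, 23 °C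
Reagents that add atoms: none
Why: Hydrogenolysis of the benzyl ether frees the primary alcohol; nothing else in 8 is reducible.

Step 6
Reactants: 9 (R)-3-[(S)-1-(tert-butyldimethylsilyloxy)-3-hydroxypropyl]pyrrolidine-2,5-dione
Product: 10 (S)-3-(tert-butyldimethylsilyloxy)-3-[(R)-2,5-dioxopyrrolidin-3-yl]propanal
Conditions: Dess–Martin periodinane, NaHCO3, CH2Cl2, 0 → 23 °C
Reagents that add atoms: none
Why: Dess–Martin oxidation gives the aldehyde under buffered, non-basic conditions that avoid β-elimination of the silyloxy group.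

Step 7
Reactants: 10 (S)-3-(tert-butyldimethylsilyloxy)-3-[(R)-2,5-dioxopyrrolidin-3-yl]propanal; 11 2-(triphenylphosphoranylidene)propanal
Product: 12 (S,E)-5-(tert-butyldimethylsilyloxy)-5-[(R)-2,5-dioxopyrrolidin-3-yl]-2-methylpent-2-enal
Conditions: toluene, 60 °C
Reagents that add atoms: none
Why: Wittig reaction with the stabilized α-methyl ylide gives the E-configured 2-methyl enal (the dienophile) under neutral conditions.

Step 8
Reactants: 12 (S,E)-5-(tert-butyldimethylsilyloxy)-5-[(R)-2,5-dioxopyrrolidin-3-yl]-2-methylpent-2-enal; 13 (E)-3-(tert-butyldimethylsilyloxy)-N,N-dimethylbuta-1,3-dien-1-amine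
Product: 15 enone aldehyde (R)-3-{(S)-1-(tert-butyldimethylsilyloxy)-2-[(1S,2R)-2-formyl-2-methyl-5-oxocyclohex-3-en-1-yl]ethyl}pyrrolidine-2,5-dione, via amino silyl enol ether cycloadduct 14 (not isolated)
Conditions: Cr(salen)SbF6 (5 mol%, chiral trivalent chromium salen complex), 4 Å sieves, CH2Cl2, −20 → 23 °C; then AcCl, CH2Cl2/Et2O, −78 °C
Reagents that add atoms: none
Why: Diels–Alder reaction: the CH2 terminus of the amino siloxy diene bonds to the β-carbon (C9) of the Lewis-acid-bound enal, the E geometry places the side chain trans to CHO and cis to the C10 methyl, the chiral chromium salen Lewis acid fixes the absolute configuration at C9/C10, and acetyl chloride then expels the amine to give the C5=C6–C7=O enone.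

Step 9
Reactants: 15 enone aldehyde; 16 2-(triphenylphosphoranylidene)acetaldehyde
Product: 17 enal (15 with the formyl group replaced by (E)-CH=CH–CHO, C1–C3)
Conditions: toluene, 90 °C
Reagents that add atoms: none
Why: Wittig reaction of the neopentyl-type aldehyde with the stabilized formylmethylene ylide gives the E enal; the ring ketone does not react with this ylide.

Step 10
Reactants: 17 enal
Product: 18 α-chloro aldehyde (C10 arm = (R)-2-chloro-3-oxopropyl)
Conditions: (2S,5S)- or (2R,5R)-5-benzyl-2-tert-butyl-3-methylimidazolidin-4-one·TFA (20 mol%, enantiomer chosen for 2R), diethyl 2,6-dimethyl-1,4-dihydropyridine-3,5-dicarboxylate (Hantzsch ester), 2,3,4,5,6,6-hexachlorocyclohexa-2,4-dien-1-one, EtOAc, −40 °C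
Reagents that add atoms: 2,3,4,5,6,6-hexachlorocyclohexa-2,4-dien-1-one, O=C1C(Cl)=C(Cl)C(Cl)=C(Cl)C1(Cl)Cl
Why: Organocatalytic reduction–chlorination cascade: the imidazolidinone forms the iminium ion of the enal only (the ring enone is a ketone), the Hantzsch ester delivers hydride to C1, and the resulting enamine is chlorinated at C2 on the face left open by the catalyst, which sets 2R.

Step 11
Reactants: 18 α-chloro aldehyde
Product: 19 chlorohydrin (C10 arm = (2R,3S)-2-chloro-3-hydroxy-4-methylpent-4-enyl)
Conditions: isopropenylmagnesium bromide (2.2 equiv), THF, −78 °C; then aq. NH4Cl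
Reagents that add atoms: isopropenylmagnesium bromide, C=C(C)[Mg]Br
Why: Grignard addition to the aldehyde, faster than to the ring ketone at −78 °C; the α-chlorine directs by the Cornforth model to the anti chlorohydrin (3S).

Step 12
Reactants: 19 chlorohydrin
Product: 20 dichloride (C10 arm = (2R,3R)-2,3-dichloro-4-methylpent-4-enyl)
Conditions: PPh3, hexachloroacetone, CH2Cl2, 0 °C
Reagents that add atoms: hexachloroacetone, O=C(C(Cl)(Cl)Cl)C(Cl)(Cl)Cl
Why: Deoxychlorination of the allylic alcohol with the triphenylphosphine–hexachloroacetone reagent, which gives the unrearranged chloride by SN2 displacement of the oxyphosphonium ion with inversion, turns 3S–OH into 3R–Cl (threo 2,3-dichloride).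

Step 13
Reactants: 20 dichloride
Product: 22 benzyloxymethyl enone (20 with CH2OCH2Ph on C8), via silyl dienol ether 21 (not isolated)
Conditions: TBSOTf (2.2 equiv), Et3N, CH2Cl2, 0 °C; then BOMCl, ZnBr2 (10 mol%), CH2Cl2, −20 → 0 °C
Reagents that add atoms: benzyl chloromethyl ether, ClCOCc1ccccc1
Why: Soft enolization can occur only at C8 (C6 is vinylic, C10 quaternary) and gives the cross-conjugated 2-silyloxy diene, whose Lewis-acid-mediated alkoxymethylation (Mukaiyama-type alkylation) puts the future C17 on C8; the C8 configuration is irrelevant.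

Step 14
Reactants: 22 benzyloxymethyl enone
Product: 23 bicyclic enone (ring A closed; 2α,3β-dichloro-4,4,10β-trimethyl, C5=C6–C7=O)
Conditions: Co(salen)Cl (5 mol%; salen = N,N′-bis(3,5-di-tert-butylsalicylidene)cyclohexane-1,2-diamine dianion), PhSiH3 (10 mol%), benzene, 22 °C, argon
Reagents that add atoms: none
Why: Proposed new method: the cobalt hydride formed from Co(salen)Cl and PhSiH3 gives a hydrogen atom to the CH2 terminus of the 1,1-disubstituted olefin (Markovnikov hydrogen-atom transfer), the tertiary C4 radical adds to C5 of the C5=C6–C7=O enone, and divalent cobalt removes the C5 hydrogen from the resulting C6 α-keto radical, which returns the hydride and the enone, so the step is a redox-neutral cycloisomerization; each elementary event is precedented, and the closest known reaction types are the cobalt-catalysed hydrogen-atom-transfer cycloisomerization of dienes and the iron-hydride reductive olefin–enone coupling. Ring A is closed in the 6-exo-trig mode (C4 onto C5, C6 outside the new ring), and the gem-dimethyl carbon and the electron-poor acceptor favour cyclization over return of the hydrogen atom. No stereocenter is created: C4 carries two methyl groups and C5 stays sp2, while the 2R and 3R chlorides are carried through because a β-chloroalkyl radical loses chlorine only slowly at room temperature. The step needs chemoselective hydrogen-atom transfer to the isopropenyl group, secured because it is the only electron-rich C=C bond in 22, and regiospecific dehydrogenation, secured because C5–H is the only hydrogen β to the C6 radical.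

Step 15
Reactants: 23 bicyclic enone
Product: 24 hydroxymethyl ketone (H-5α; C6H2; 7-oxo; 8-CH2OH)
Conditions: H2 (4 atm), Pd(OH)2/C, EtOAc, 23 °C
Reagents that add atoms: none
Why: Heterogeneous hydrogenation adds H2 syn to the C5=C6 bond from the α-face, opposite the axial C10 methyl and the 4β-methyl, which gives H-5α (trans ring fusion), and the benzyl ether is cleaved by hydrogenolysis in the same operation.

Step 16
Reactants: 24 hydroxymethyl ketone
Product: 26 methylene ketone (7-oxo; C8=C17H2), via mesylate 25 (not isolated)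
Conditions: MsCl, Et3N, CH2Cl2, 0 °C; then DBU, 23 °C
Reagents that add atoms: none
Why: Mesylation of the primary alcohol and E1cB elimination of the β-mesyloxy ketone give the exocyclic α-methylene ketone and remove the C8 stereocenter.

Step 17
Reactants: 26 methylene ketone
Product: 27 7β-alcohol
Conditions: NaBH4, CeCl3·7H2O, MeOH, −78 °C
Reagents that add atoms: none
Why: Luche reduction: 1,2-selective hydride addition to the enone by axial attack on the α-face gives the equatorial 7β-alcohol (7S).

Step 18
Reactants: 27 7β-alcohol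
Product: 28 7β-acetate (12-O-TBS haterumaimide A)
Conditions: Ac2O, pyridine, DMAP (cat.), CH2Cl2, 0 → 23 °C
Reagents that add atoms: acetic anhydride, CC(=O)OC(C)=O
Why: Acylation of the only free hydroxyl group (O-12 is silylated) installs the 7β-acetate with retention.

Step 19
Reactants: 28 7β-acetate
Product: 29 haterumaimide A
Conditions: HF·pyridine, THF/pyridine, 0 → 23 °C
Reagents that add atoms: none
Why: Fluoride-mediated cleavage of the secondary silyl ether frees the 12-hydroxyl group under conditions that leave the allylic acetate, the imide and the chlorides intact.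

**Compound list**

1 | (R)-4-benzyloxazolidin-2-one | O=C1N[C@H](Cc2ccccc2)CO1 | starting material
2 | methyl 4-chloro-4-oxobutanoate | COC(=O)CCC(Cl)=O | starting material
3 | (R)-4-benzyl-3-(4-methoxy-4-oxobutanoyl)oxazolidin-2-one | COC(=O)CCC(=O)N1[C@H](Cc2ccccc2)COC1=O | intermediate
4 | 3-(benzyloxy)propanal | O=CCCOCc1ccccc1 | starting material
5 | methyl (3R,4S)-3-[(R)-4-benzyl-2-oxooxazolidine-3-carbonyl]-6-(benzyloxy)-4-hydroxyhexanoate | c1ccccc1COCC[C@H](O)[C@H](C(=O)N1[C@H](Cc2ccccc2)COC1=O)CC(=O)OC | intermediate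
6 | methyl (3R,4S)-3-[(R)-4-benzyl-2-oxooxazolidine-3-carbonyl]-6-(benzyloxy)-4-(tert-butyldimethylsilyloxy)hexanoate | c1ccccc1COCC[C@H](O[Si](C)(C)C(C)(C)C)[C@H](C(=O)N1[C@H](Cc2ccccc2)COC1=O)CC(=O)OC | intermediate
7 | carboxamide ester: methyl (3R,4S)-6-(benzyloxy)-4-(tert-butyldimethylsilyloxy)-3-carbamoylhexanoate | c1ccccc1COCC[C@H](O[Si](C)(C)C(C)(C)C)[C@H](C(N)=O)CC(=O)OC | intermediate (not isolated)
8 | (R)-3-[(S)-3-(benzyloxy)-1-(tert-butyldimethylsilyloxy)propyl]pyrrolidine-2,5-dione | c1ccccc1COCC[C@H](O[Si](C)(C)C(C)(C)C)[C@H]1CC(=O)NC1=O | intermediate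
9 | (R)-3-[(S)-1-(tert-butyldimethylsilyloxy)-3-hydroxypropyl]pyrrolidine-2,5-dione | OCC[C@H](O[Si](C)(C)C(C)(C)C)[C@H]1CC(=O)NC1=O | intermediate
10 | (S)-3-(tert-butyldimethylsilyloxy)-3-[(R)-2,5-dioxopyrrolidin-3-yl]propanal | O=CC[C@H](O[Si](C)(C)C(C)(C)C)[C@H]1CC(=O)NC1=O | intermediate
11 | 2-(triphenylphosphoranylidene)propanal | CC(C=O)=P(c1ccccc1)(c1ccccc1)c1ccccc1 | starting material
12 | (S,E)-5-(tert-butyldimethylsilyloxy)-5-[(R)-2,5-dioxopyrrolidin-3-yl]-2-methylpent-2-enal | O=C/C(C)=C/C[C@H](O[Si](C)(C)C(C)(C)C)[C@H]1CC(=O)NC1=O | intermediate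
13 | (E)-3-(tert-butyldimethylsilyloxy)-N,N-dimethylbuta-1,3-dien-1-amine | CN(C)/C=C/C(=C)O[Si](C)(C)C(C)(C)C | starting material
14 | amino silyl enol ether cycloadduct: cyclohexene with NMe2 on C5, C6=C7 silyl enol ether, C10 methyl and formyl, C9 side chain (methyl cis to side chain; C5 epimers) | CN(C)C1C=C(O[Si](C)(C)C(C)(C)C)C[C@H](C[C@H](O[Si](C)(C)C(C)(C)C)[C@H]2CC(=O)NC2=O)[C@@]1(C)C=O | intermediate (not isolated)
15 | enone aldehyde: (R)-3-{(S)-1-(tert-butyldimethylsilyloxy)-2-[(1S,2R)-2-formyl-2-methyl-5-oxocyclohex-3-en-1-yl]ethyl}pyrrolidine-2,5-dione | O=C1C=C[C@](C)(C=O)[C@@H](C[C@H](O[Si](C)(C)C(C)(C)C)[C@H]2CC(=O)NC2=O)C1 | intermediate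
16 | 2-(triphenylphosphoranylidene)acetaldehyde | O=CC=P(c1ccccc1)(c1ccccc1)c1ccccc1 | starting material
17 | enal: 15 with the formyl group replaced by (E)-3-oxoprop-1-enyl; ring and side-chain stereocentres unchanged | O=C1C=C[C@](C)(/C=C/C=O)[C@@H](C[C@H](O[Si](C)(C)C(C)(C)C)[C@H]2CC(=O)NC2=O)C1 | intermediate
18 | α-chloro aldehyde: C10 arm = (R)-2-chloro-3-oxopropyl | O=C1C=C[C@](C)(C[C@@H](Cl)C=O)[C@@H](C[C@H](O[Si](C)(C)C(C)(C)C)[C@H]2CC(=O)NC2=O)C1 | intermediate
19 | chlorohydrin: C10 arm = (2R,3S)-2-chloro-3-hydroxy-4-methylpent-4-enyl | O=C1C=C[C@](C)(C[C@@H](Cl)[C@@H](O)C(C)=C)[C@@H](C[C@H](O[Si](C)(C)C(C)(C)C)[C@H]2CC(=O)NC2=O)C1 | intermediate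
20 | dichloride: C10 arm = (2R,3R)-2,3-dichloro-4-methylpent-4-enyl | O=C1C=C[C@](C)(C[C@@H](Cl)[C@H](Cl)C(C)=C)[C@@H](C[C@H](O[Si](C)(C)C(C)(C)C)[C@H]2CC(=O)NC2=O)C1 | intermediate
21 | silyl dienol ether: C5=C6–C7(OTBS)=C8 diene of 20 | C1=C(O[Si](C)(C)C(C)(C)C)C=C[C@](C)(C[C@@H](Cl)[C@H](Cl)C(C)=C)[C@H]1C[C@H](O[Si](C)(C)C(C)(C)C)[C@H]1CC(=O)NC1=O | intermediate (not isolated)
22 | benzyloxymethyl enone: 20 with CH2OCH2Ph on C8 (C8 epimers) | c3ccccc3COCC1C(=O)C=C[C@](C)(C[C@@H](Cl)[C@H](Cl)C(C)=C)[C@H]1C[C@H](O[Si](C)(C)C(C)(C)C)[C@H]1CC(=O)NC1=O | intermediate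
23 | bicyclic enone: 2α,3β-dichloro-4,4,10β-trimethyl decalin with C5=C6–C7=O, 8-benzyloxymethyl (epimers), H-9α and the 9β side chain CH2–CH(OTBS)–succinimidyl (12S,13R) | c3ccccc3COCC1C(=O)C=C2C(C)(C)[C@@H](Cl)[C@H](Cl)C[C@]2(C)[C@H]1C[C@H](O[Si](C)(C)C(C)(C)C)[C@H]1CC(=O)NC1=O | intermediate
24 | hydroxymethyl ketone: trans-decalin (H-5α), 7-oxo, 8-CH2OH (epimers) | OCC1C(=O)C[C@H]2C(C)(C)[C@@H](Cl)[C@H](Cl)C[C@]2(C)[C@H]1C[C@H](O[Si](C)(C)C(C)(C)C)[C@H]1CC(=O)NC1=O | intermediate
25 | mesylate of 24 | CS(=O)(=O)OCC1C(=O)C[C@H]2C(C)(C)[C@@H](Cl)[C@H](Cl)C[C@]2(C)[C@H]1C[C@H](O[Si](C)(C)C(C)(C)C)[C@H]1CC(=O)NC1=O | intermediate (not isolated)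
26 | methylene ketone: 7-oxo-8(17)-ene | C=C1C(=O)C[C@H]2C(C)(C)[C@@H](Cl)[C@H](Cl)C[C@]2(C)[C@H]1C[C@H](O[Si](C)(C)C(C)(C)C)[C@H]1CC(=O)NC1=O | intermediate
27 | 7β-alcohol (7S) | C=C1[C@@H](O)C[C@H]2C(C)(C)[C@@H](Cl)[C@H](Cl)C[C@]2(C)[C@H]1C[C@H](O[Si](C)(C)C(C)(C)C)[C@H]1CC(=O)NC1=O | intermediate
28 | 7β-acetate (12-O-TBS haterumaimide A) | C=C1[C@@H](OC(C)=O)C[C@H]2C(C)(C)[C@@H](Cl)[C@H](Cl)C[C@]2(C)[C@H]1C[C@H](O[Si](C)(C)C(C)(C)C)[C@H]1CC(=O)NC1=O | intermediate
29 | haterumaimide A (2R,3R,5R,7S,9R,10R,12S,13R) | C=C1[C@@H](OC(C)=O)C[C@H]2C(C)(C)[C@@H](Cl)[C@H](Cl)C[C@]2(C)[C@H]1C[C@H](O)[C@H]1CC(=O)NC1=O | target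

**Step count.** Total: 19 steps. Longest linear sequence: 19 steps (1 and 2 to 29).

**Steps most likely to fail**

Step 14 (proposed new method). The tertiary C4 radical may hand its hydrogen atom back to cobalt before it cyclizes (olefin migration into C3=C4 with loss of the C3 stereocenter), may lose the β-chlorine, or the C6 radical may be reduced instead of dehydrogenated. The fallback uses known chemistry and sets out from 22. Iron-hydride reductive olefin–enone coupling (Fe(acac)3, PhSiH3, EtOH/ethylene glycol, 60 °C) closes ring A and should give the cis-fused saturated ketone F1, because the tether attacks the enone face on which it sits. Palladium-catalysed aerobic α,β-dehydrogenation (Pd(TFA)2, DMSO, O2, AcOH, 80 °C) on the unsubstituted α-CH2 side (C6) then erases C5 and returns to 23.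

Step 12. The allylic oxyphosphonium ion may be displaced with allylic transposition (SN2′), may ionize, or may be opened with participation of the neighbouring C2 chlorine, which would scramble or retain the C3 configuration. The fallback sets out from 18. Wittig reaction with isopropylidenetriphenylphosphorane (2 equiv, one spent on the imide N–H) gives the prenyl-type allylic chloride F2. Ene-type allylic chlorination with hypochlorous acid (Ca(OCl)2, solid CO2, CH2Cl2/H2O, 0 °C) then installs the C3 chlorine with shift of the double bond into the isopropenyl position and returns to 20. The C3 configuration then depends on the facial bias of the allylic chloride, and a minor epimer would be separated.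

Step 15. Hydrogen delivery to C5, which is flanked by two quaternary carbons, may be slow or occur from both faces, and prolonged exposure may start C–Cl hydrogenolysis. The fallback sets out from 23. Hydrogen-atom-transfer conjugate reduction (Mn(dpm)3, PhSiH3, iPrOH, 23 °C) transfers hydrogen stepwise to C5 from the open α-face and gives the trans-fused benzyl ether F3. Ordinary hydrogenolysis (H2, Pd/C, EtOAc) then returns to 24.

**Further compounds**

F1 | step 14 | cis-fused saturated ketone: 23 with H-5β and C6H2 | c3ccccc3COCC1C(=O)C[C@@H]2C(C)(C)[C@@H](Cl)[C@H](Cl)C[C@]2(C)[C@H]1C[C@H](O[Si](C)(C)C(C)(C)C)[C@H]1CC(=O)NC1=O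
F2 | step 12 | prenyl-type allylic chloride: C10 arm = (R)-2-chloro-4-methylpent-3-enyl | O=C1C=C[C@](C)(C[C@@H](Cl)C=C(C)C)[C@@H](C[C@H](O[Si](C)(C)C(C)(C)C)[C@H]2CC(=O)NC2=O)C1
F3 | step 15 | trans-fused benzyl ether: 24 with the C17 hydroxyl still benzylated | c3ccccc3COCC1C(=O)C[C@H]2C(C)(C)[C@@H](Cl)[C@H](Cl)C[C@]2(C)[C@H]1C[C@H](O[Si](C)(C)C(C)(C)C)[C@H]1CC(=O)NC1=O
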